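## Retrosynthetic overview

- Target 14 comes from O-methylation of the 6-hydroxyflavone 13.
- 13 comes from phenolic 1,3-diketone 11 by closing ring C at the C8a–O1 bond. The feature used is that in ring A the unsubstituted C8a–H lies para to the C6 oxygen, so oxidising a free C6 phenol makes exactly that carbon electrophilic towards the enol oxygen of the diketone.
- 11 comes from aldol 9 by oxidation and debenzylation; 9 is the C3–C4 aldol union of ring B methyl ketone 3 and ring A aldehyde 7.
- 3 comes from 1,2,4-trimethoxybenzene 1 by directed ortho-lithiation and acetylation; 7 comes from 2,3-dihydroxybenzaldehyde 4 by 3-O-benzylation and 2-O-methylation.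
- Rings A and B are bought as arenes; ring C is the only ring formed (step 7).

Key step: step 7

Remark: aldol 9 and the transient dienone 12 are racemic; both stereocentres are removed on the way and the target is achiral. n-BuLi, LiN(SiMe3)2 solution, N-methoxy-N-methylacetamide, benzyl bromide, iodomethane and Dess–Martin periodinane are taken as purchased reagents.

## Route

Step 1
Reactants: 1 1,2,4-trimethoxybenzene
Product: 3 1-(2,3,6-trimethoxyphenyl)ethan-1-one, via (2,3,6-trimethoxyphenyl)lithium 2 (not isolated)
Conditions: n-BuLi (1.1 equiv), TMEDA, THF, 0 °C to rt; then N-methoxy-N-methylacetamide, −78 °C to 0 °C; dilute aq. HCl work-up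
Reagents that add atoms: N-methoxy-N-methylacetamide, CC(=O)N(C)OC; n-butyllithium, [Li]CCCC (supplies only the lithium of 2)
Why: Directed ortho-metalation removes the proton flanked by the C2 and C4 methoxy groups, and the aryllithium is acylated once by the Weinreb amide because the chelated tetrahedral adduct survives until work-up.

Step 2
Reactants: 4 2,3-dihydroxybenzaldehyde
Product: 6 3-(benzyloxy)-2-hydroxybenzaldehyde, via disodium 3-formylbenzene-1,2-diolate 5 (not isolated)
Conditions: NaH (2.2 equiv), DMSO, rt; then BnBr (1.0 equiv), rt; dilute aq. HCl work-up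
Reagents that add atoms: benzyl bromide, BrCc1ccccc1; sodium hydride, [Na+].[H-] (supplies only the sodium of 5)
Why: Williamson etherification of the dianion should go at the 3-phenoxide, the more nucleophilic oxygen, because the 2-phenoxide is delocalised into the formyl group and held in a sodium chelate.

Step 3
Reactants: 6 3-(benzyloxy)-2-hydroxybenzaldehyde
Product: 7 3-(benzyloxy)-2-methoxybenzaldehyde
Conditions: MeI, K2CO3, DMF, rt
Reagents that add atoms: iodomethane, CI
Why: Williamson O-methylation of the chelated salicylaldehyde hydroxyl in a dipolar aprotic solvent, with no other alkylatable site in 6.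

Step 4
Reactants: 3 1-(2,3,6-trimethoxyphenyl)ethan-1-one; 7 3-(benzyloxy)-2-methoxybenzaldehyde
Product: 9 3-[3-(benzyloxy)-2-methoxyphenyl]-3-hydroxy-1-(2,3,6-trimethoxyphenyl)propan-1-one (racemic), via lithium 1-(2,3,6-trimethoxyphenyl)ethen-1-olate 8 (not isolated)
Conditions: LiN(SiMe3)2 (1.05 equiv), THF, −78 °C; then 7, −78 °C; AcOH quench at −78 °C
Reagents that add atoms: lithium bis(trimethylsilyl)amide, [Li+].C[Si](C)(C)[N-][Si](C)(C)C (supplies only the lithium of 8)
Why: Directed crossed aldol addition, in which the methyl ketone is fully enolised before the non-enolisable aldehyde is added; the carbinol centre forms racemic, which does not matter because step 5 oxidises it away.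

Step 5
Reactants: 9 3-[3-(benzyloxy)-2-methoxyphenyl]-3-hydroxy-1-(2,3,6-trimethoxyphenyl)propan-1-one
Product: 10 1-[3-(benzyloxy)-2-methoxyphenyl]-3-(2,3,6-trimethoxyphenyl)propane-1,3-dione
Conditions: Dess–Martin periodinane (1.3 equiv), CH2Cl2, 0 °C to rt
Reagents that add atoms: none
Why: Dess–Martin oxidation of a β-hydroxy ketone to the 1,3-diketone runs under near-neutral conditions, which avoids retro-aldol cleavage and dehydration.

Step 6
Reactants: 10 1-[3-(benzyloxy)-2-methoxyphenyl]-3-(2,3,6-trimethoxyphenyl)propane-1,3-dione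
Product: 11 1-(3-hydroxy-2-methoxyphenyl)-3-(2,3,6-trimethoxyphenyl)propane-1,3-dione
Conditions: H2 (1 atm), Pd/C, EtOAc, rt
Reagents that add atoms: none
Why: Catalytic hydrogenolysis of the benzyl aryl ether, under which the enolised diaryl 1,3-diketone and the methyl ethers should be inert.

Step 7
Reactants: 11 1-(3-hydroxy-2-methoxyphenyl)-3-(2,3,6-trimethoxyphenyl)propane-1,3-dione
Product: 13 6-hydroxy-5-methoxy-2-(2,3,6-trimethoxyphenyl)-4H-chromen-4-one, via 8aH-chromene-4,6-dione tautomer 12 (not isolated)
Conditions: undivided cell, graphite anode, platinum cathode, n-Bu4NPF6 (0.1 M), 2,6-lutidine (3 equiv), (CF3)2CHOH, 5 mM in 11, rt, N2, constant potential at the first anodic wave of 11 (Ag/AgCl reference), stopped at 2.0–2.1 F/mol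
Reagents that add atoms: none
Why: Proposed new method: base-assisted loss of two electrons and one proton from the C6 phenol at the anode should give a phenoxonium ion with positive charge at C8a (para to the C6 oxygen), C5 and C7, the distal enol oxygen of the diketone adds to C8a to give dienone 12, and loss of the C8a proton re-aromatises ring A to phenol 13, while the cathode balances the charge by H2 evolution from the solvent. The closest known reaction types are anodic phenol oxidation with intramolecular capture of the phenoxonium ion by oxygen nucleophiles, anodic dehydrogenative lactonisation of biaryl-2-carboxylic acids and oxidative phenol coupling of hydroxybenzophenones to xanthones; closure by an enol oxygen onto an arene C–H to give a flavone is not among them. Ring C closes through the six atoms O1–C2=C3–C4–C4a–C8a, a six-membered closure that is exo with respect to the C8=C8a bond of the cation and has the geometry of the classical cyclodehydration of 2'-hydroxy diketones; no stereocentre remains in 13. Three selectivities are needed: oxidation of the phenol and not of ring B or the enol, which the low potential of the lutidine-bound phenol and potentiostatic control should secure; attack at C8a–H and not ipso at the methoxylated C5, secured because only the C8a adduct can lose a proton and aromatise irreversibly whereas the C5 adduct is a mixed ketal that can re-ionise in (CF3)2CHOH; and bonding through oxygen, which is certain because the central carbon of the diketone and the C4 carbonyl oxygen could reach C8a only through four-membered rings. Intermolecular coupling and over-oxidation of 13, itself a para-oxygenated phenol, are to be held back by high dilution, the weakly nucleophilic solvent and stopping at two faradays per mole.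

Step 8
Reactants: 13 6-hydroxy-5-methoxy-2-(2,3,6-trimethoxyphenyl)-4H-chromen-4-one
Product: 14 5,6-dimethoxy-2-(2,3,6-trimethoxyphenyl)-4H-chromen-4-one (5,6,2',3',6'-pentamethoxyflavone)
Conditions: MeI, K2CO3, acetone, reflux
Reagents that add atoms: iodomethane, CI
Why: Williamson methylation of the only free hydroxyl should give the pentamethyl ether without touching the pyranone.

## Compound list

1 | 1,2,4-trimethoxybenzene | COc1ccc(OC)c(OC)c1 | starting material
2 | (2,3,6-trimethoxyphenyl)lithium | [Li]c1c(OC)ccc(OC)c1OC | intermediate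
3 | 1-(2,3,6-trimethoxyphenyl)ethan-1-one | COc1ccc(OC)c(C(C)=O)c1OC | intermediate
4 | 2,3-dihydroxybenzaldehyde | O=Cc1cccc(O)c1O | starting material
5 | disodium 3-formylbenzene-1,2-diolate | O=Cc1cccc([O-])c1[O-].[Na+].[Na+] | intermediate
6 | 3-(benzyloxy)-2-hydroxybenzaldehyde | O=Cc1cccc(OCc2ccccc2)c1O | intermediate
7 | 3-(benzyloxy)-2-methoxybenzaldehyde | COc1c(C=O)cccc1OCc1ccccc1 | intermediate
8 | lithium 1-(2,3,6-trimethoxyphenyl)ethen-1-olate | [Li+].[O-]C(=C)c1c(OC)ccc(OC)c1OC | intermediate
9 | 3-[3-(benzyloxy)-2-methoxyphenyl]-3-hydroxy-1-(2,3,6-trimethoxyphenyl)propan-1-one (racemic) | COc1ccc(OC)c(C(=O)CC(O)c2cccc(OCc3ccccc3)c2OC)c1OC | intermediate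
10 | 1-[3-(benzyloxy)-2-methoxyphenyl]-3-(2,3,6-trimethoxyphenyl)propane-1,3-dione | COc1ccc(OC)c(C(=O)CC(=O)c2cccc(OCc3ccccc3)c2OC)c1OC | intermediate
11 | 1-(3-hydroxy-2-methoxyphenyl)-3-(2,3,6-trimethoxyphenyl)propane-1,3-dione | COc1ccc(OC)c(C(=O)CC(=O)c2cccc(O)c2OC)c1OC | intermediate
12 | 5-methoxy-2-(2,3,6-trimethoxyphenyl)-8aH-chromene-4,6-dione (racemic) | COc1ccc(OC)c(C2=CC(=O)C3=C(OC)C(=O)C=CC3O2)c1OC | intermediate
13 | 6-hydroxy-5-methoxy-2-(2,3,6-trimethoxyphenyl)-4H-chromen-4-one | COc1ccc(OC)c(-c2cc(=O)c3c(OC)c(O)ccc3o2)c1OC | intermediate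
14 | 5,6-dimethoxy-2-(2,3,6-trimethoxyphenyl)-4H-chromen-4-one (5,6,2',3',6'-pentamethoxyflavone) | COc1ccc(OC)c(-c2cc(=O)c3c(OC)c(OC)ccc3o2)c1OC | target

## Step count and risks

Total step count: 8. Longest linear sequence: 7 steps (4 to 14 through steps 2 to 8).

Steps most likely to fail:

1. Step 7. Oxidation may take place at the trimethoxyarene or at the diketone enol instead of the phenol, the oxidised phenol may couple intermolecularly before it cyclises, or the product phenol may be oxidised further. The fallback forms the same C8a–O1 bond by known copper-catalysed Ullmann-type O-arylation of a 2-bromoaryl 1,3-diketone. It sets out from 7: NBS in DMF should brominate para to the benzyloxy group to give 3-(benzyloxy)-6-bromo-2-methoxybenzaldehyde F1; addition of enolate 8 under the conditions of step 4 gives 3-[3-(benzyloxy)-6-bromo-2-methoxyphenyl]-3-hydroxy-1-(2,3,6-trimethoxyphenyl)propan-1-one F2; Dess–Martin oxidation gives 1-[3-(benzyloxy)-6-bromo-2-methoxyphenyl]-3-(2,3,6-trimethoxyphenyl)propane-1,3-dione F3; CuI, K2CO3 in DMF at 100 °C should close ring C to 6-(benzyloxy)-5-methoxy-2-(2,3,6-trimethoxyphenyl)-4H-chromen-4-one F4; hydrogenolysis with H2 and Pd/C comes back to the route at 13.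

2. Step 2. Alkylation may occur at the 2-oxygen or at both oxygens. The fallback sets out from 4: exhaustive benzylation with BnBr and K2CO3 in DMF gives 2,3-bis(benzyloxy)benzaldehyde F5, and chelation-controlled cleavage of the benzyl ether ortho to the formyl group with MgBr2·OEt2 in toluene/ether comes back to the route at 6.

3. Step 4. The lithium aldolate may revert by retro-aldol cleavage or dehydrate to the chalcone during the reaction or the quench. The fallback makes the enone on purpose and brings in the oxygen afterwards. It sets out from 3 and 7: Claisen–Schmidt condensation with KOH in EtOH gives (E)-3-[3-(benzyloxy)-2-methoxyphenyl]-1-(2,3,6-trimethoxyphenyl)prop-2-en-1-one F6; Weitz–Scheffer epoxidation with H2O2 and NaOH in MeOH gives trans-[3-[3-(benzyloxy)-2-methoxyphenyl]oxiran-2-yl](2,3,6-trimethoxyphenyl)methanone F7 as the racemate; isomerisation of the α,β-epoxy ketone with Pd(PPh3)4 (zerovalent palladium) and 1,2-bis(diphenylphosphino)ethane in toluene at 100 °C comes back to the route at 10.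

## Further compounds

F1 | step 7 | 3-(benzyloxy)-6-bromo-2-methoxybenzaldehyde | COc1c(C=O)c(Br)ccc1OCc1ccccc1
F2 | step 7 | 3-[3-(benzyloxy)-6-bromo-2-methoxyphenyl]-3-hydroxy-1-(2,3,6-trimethoxyphenyl)propan-1-one (racemic) | COc1ccc(OC)c(C(=O)CC(O)c2c(Br)ccc(OCc3ccccc3)c2OC)c1OC
F3 | step 7 | 1-[3-(benzyloxy)-6-bromo-2-methoxyphenyl]-3-(2,3,6-trimethoxyphenyl)propane-1,3-dione | COc1ccc(OC)c(C(=O)CC(=O)c2c(Br)ccc(OCc3ccccc3)c2OC)c1OC
F4 | step 7 | 6-(benzyloxy)-5-methoxy-2-(2,3,6-trimethoxyphenyl)-4H-chromen-4-one | COc1ccc(OC)c(-c2cc(=O)c3c(OC)c(OCc4ccccc4)ccc3o2)c1OC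
F5 | step 2 | 2,3-bis(benzyloxy)benzaldehyde | O=Cc1cccc(OCc2ccccc2)c1OCc1ccccc1
F6 | step 4 | (E)-3-[3-(benzyloxy)-2-methoxyphenyl]-1-(2,3,6-trimethoxyphenyl)prop-2-en-1-one | COc1ccc(OC)c(C(=O)/C=C/c2cccc(OCc3ccccc3)c2OC)c1OC
F7 | step 4 | trans-[3-[3-(benzyloxy)-2-methoxyphenyl]oxiran-2-yl](2,3,6-trimethoxyphenyl)methanone (racemic, one enantiomer drawn) | COc1ccc(OC)c(C(=O)[C@@H]2O[C@H]2c4cccc(OCc3ccccc3)c4OC)c1OC
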